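**Strategy**

The dihydropyranone ring (O1, C2=O, C3=C4, C5H2, C6H) is opened across two ring bonds, C4–C5 and O1–C6. Ring atoms O1, C2, C3 and C4 are then exactly propiolic acid, and C5–C6 is the terminal alkene of an open-chain homoallylic silyl ether. A gold-catalysed formal [4+2] annulation joins the two in one operation, closes the ring and sets C6 under catalyst control. The precursor is the tris(silyl ether) of an all-anti heptadec-1-ene-4,6,8-triol, grown from 1-decanol by three iridium-catalysed allylations with one repeating C3 unit (allyl acetate) and one catalyst type, the ligand antipode alternating; ozonolysis–reduction links the cycles, which run on unprotected diol and triol.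

Key step: step 7

Assumption 1: the iridium allylation is taken to follow the sense (R)-ligand → (S)-configured nonyl–CH(OH)–CH2CH=CH2 (equivalently (S)-ligand → (S,S)-diol from 1,3-propanediol); if a substrate shows the opposite sense, the ligand antipodes are exchanged and nothing else changes.

Assumption 2: which antipode of the chiral digold catalyst favours (6S) in step 7 cannot be predicted with confidence; it would be fixed by running both, and the route is written with the (R)-ligand.

**Route**

Step 1
Reactants: 1 1-decanol; 2 allyl acetate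
Product: 4 (S)-tridec-1-en-4-ol, via decanal 3 (not isolated)
Conditions: [Ir(cod)Cl]2 (2.5 mol %), (R)-Cl,MeO-BIPHEP (5 mol %), 4-chloro-3-nitrobenzoic acid (10 mol %), Cs2CO3 (20 mol %), THF, 100 °C, sealed tube
Reagents that add atoms: none
Why: Krische allylation (iridium-catalysed transfer-hydrogenative carbonyl allylation): the cyclometallated π-allyl iridium C,O-benzoate dehydrogenates 1 to decanal 3 and the allyliridium adds through a closed chair transition state, the (R)-ligand setting the carbinol centre as (S).

Step 2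
Reactants: 4 (S)-tridec-1-en-4-ol
Product: 6 (S)-dodecane-1,3-diol, via ozonide 5 (not isolated)
Conditions: O3, CH2Cl2, −78 °C; then NaBH4, MeOH, −78 °C to rt
Reagents that add atoms: ozone, [O-][O+]=O
Why: Ozonolysis with reductive work-up: cycloaddition and cycloreversion give the ozonide, which NaBH4 reduces to the primary alcohol while the carbinol centre is untouched.

Step 3
Reactants: 6 (S)-dodecane-1,3-diol; 2 allyl acetate
Product: 8 (4S,6S)-pentadec-1-ene-4,6-diol, via (S)-3-hydroxydodecanal 7 (not isolated)
Conditions: [Ir(cod)Cl]2 (5 mol %), (S)-Cl,MeO-BIPHEP (10 mol %), 4-chloro-3-nitrobenzoic acid (20 mol %), Cs2CO3 (40 mol %), THF, 100 °C, sealed tube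
Reagents that add atoms: none
Why: Krische allylation of an unprotected 1,3-diol: only the primary alcohol is dehydrogenated, the transient β-hydroxy aldehyde stays at low concentration, and the (S)-ligand should set the new carbinol centre anti to the existing one under catalyst control.

Step 4
Reactants: 8 (4S,6S)-pentadec-1-ene-4,6-diol
Product: 10 (3S,5S)-tetradecane-1,3,5-triol, via ozonide 9 (not isolated)
Conditions: O3, CH2Cl2, −78 °C; then NaBH4, MeOH, −78 °C to rt
Reagents that add atoms: ozone, [O-][O+]=O
Why: Ozonolysis with reductive work-up as in step 2; neither carbinol centre is touched.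

Step 5
Reactants: 10 (3S,5S)-tetradecane-1,3,5-triol; 2 allyl acetate
Product: 12 (4R,6R,8S)-heptadec-1-ene-4,6,8-triol, via dihydroxy aldehyde 11 (not isolated)
Conditions: [Ir(cod)Cl]2 (5 mol %), (R)-Cl,MeO-BIPHEP (10 mol %), 4-chloro-3-nitrobenzoic acid (20 mol %), Cs2CO3 (40 mol %), THF, 100 °C, sealed tube
Reagents that add atoms: none
Why: Third Krische allylation, now on the 1,3,5-triol: site-selective dehydrogenation of the primary alcohol and catalyst-directed addition with the (R)-ligand should set the third carbinol centre anti to its neighbour, completing the all-anti triol.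

Step 6
Reactants: 12 (4R,6R,8S)-heptadec-1-ene-4,6,8-triol
Product: 13 (4R,6R,8S)-4,6,8-tris(tert-butyldimethylsilyloxy)heptadec-1-ene
Conditions: TBSOTf (4 equiv), 2,6-lutidine (6 equiv), CH2Cl2, 0 °C to rt
Reagents that add atoms: tert-butyldimethylsilyl trifluoromethanesulfonate (TBSOTf), CC(C)(C)[Si](C)(C)OS(=O)(=O)C(F)(F)F
Why: Silylation of the three secondary hydroxyls with the reactive silyl triflate removes every free OH that would otherwise add to a gold-activated alkyne.

Step 7
Reactants: 13 (4R,6R,8S)-4,6,8-tris(tert-butyldimethylsilyloxy)heptadec-1-ene; 14 propiolic acid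
Product: 15 (6S)-6-[(2R,4R,6S)-2,4,6-tris(tert-butyldimethylsilyloxy)pentadecyl]-5,6-dihydro-2H-pyran-2-one
Conditions: (R)-DTBM-SEGPHOS(AuCl)2 (5 mol %), AgSbF6 (5 mol %), 4 Å MS, CHCl3, rt, slow addition of 14 (3 equiv)
Reagents that add atoms: none
Why: Cationic monovalent gold π-activates the alkyne of 14; the CH2 terminus of the alkene (C5) attacks the β-carbon (C4) anti to gold and the carboxyl oxygen captures the positive charge developing at C6 in a concerted, asynchronous event, after which protodeauration at C3 releases the lactone. The closest known reaction type is the gold-catalysed formal [4+2] annulation of propiolic acids with alkenes to α,β-unsaturated δ-lactones. The dihydropyranone ring is closed by an intermolecular C–C bond formation followed by a 6-endo Markovnikov capture of the alkene-derived cation by the carboxyl group, which anti-carboauration has placed cis to C5. C6 is the only new stereocentre; its (S) configuration is set by the face of the alkene that enters the chiral pocket of the bisphosphine digold catalyst, the ligand antipode being matched to the C8 silyloxy centre. The step needs Markovnikov regioselectivity (secured by secondary over primary cation character), annulation in preference to enyne cross metathesis (secured by the monosubstituted alkene, the metathesis pathway belonging to 1,2-disubstituted alkenes) and chemoselectivity for the alkene over oxygen nucleophiles (secured by silylation of all hydroxyls and slow addition of the acid).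

Step 8
Reactants: 15 (6S)-6-[(2R,4R,6S)-2,4,6-tris(tert-butyldimethylsilyloxy)pentadecyl]-5,6-dihydro-2H-pyran-2-one
Product: 16 (6S)-6-[(2S,4R,6S)-2,4,6-trihydroxypentadecyl]-5,6-dihydro-2H-pyran-2-one
Conditions: HF (48 % aq.), MeCN, 0 °C to rt
Reagents that add atoms: none
Why: Acidic fluoride cleavage of the three silyl ethers; the mildly acidic medium should leave the enoate lactone intact and disfavour the base-induced oxa-Michael addition of the C8 hydroxyl.

**Compound list**

1 | 1-decanol | CCCCCCCCCCO | starting material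
2 | allyl acetate | CC(=O)OCC=C | starting material
3 | decanal | CCCCCCCCCC=O | intermediate (not isolated)
4 | (S)-tridec-1-en-4-ol | CCCCCCCCC[C@H](O)CC=C | intermediate
5 | (2S)-1-(1,2,4-trioxolan-3-yl)undecan-2-ol (ozonide of 4) | CCCCCCCCC[C@H](O)CC1OCOO1 | intermediate (not isolated)
6 | (S)-dodecane-1,3-diol | CCCCCCCCC[C@H](O)CCO | intermediate
7 | (S)-3-hydroxydodecanal | CCCCCCCCC[C@H](O)CC=O | intermediate (not isolated)
8 | (4S,6S)-pentadec-1-ene-4,6-diol | CCCCCCCCC[C@H](O)C[C@@H](O)CC=C | intermediate
9 | (2R,4S)-1-(1,2,4-trioxolan-3-yl)tridecane-2,4-diol (ozonide of 8) | CCCCCCCCC[C@H](O)C[C@@H](O)CC1OCOO1 | intermediate (not isolated)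
10 | (3S,5S)-tetradecane-1,3,5-triol | CCCCCCCCC[C@H](O)C[C@@H](O)CCO | intermediate
11 | (3R,5S)-3,5-dihydroxytetradecanal | CCCCCCCCC[C@H](O)C[C@@H](O)CC=O | intermediate (not isolated)
12 | (4R,6R,8S)-heptadec-1-ene-4,6,8-triol | CCCCCCCCC[C@H](O)C[C@@H](O)C[C@H](O)CC=C | intermediate
13 | (4R,6R,8S)-4,6,8-tris(tert-butyldimethylsilyloxy)heptadec-1-ene | CCCCCCCCC[C@H](O[Si](C)(C)C(C)(C)C)C[C@@H](O[Si](C)(C)C(C)(C)C)C[C@H](O[Si](C)(C)C(C)(C)C)CC=C | intermediate
14 | propiolic acid | C#CC(=O)O | starting material
15 | (6S)-6-[(2R,4R,6S)-2,4,6-tris(tert-butyldimethylsilyloxy)pentadecyl]-5,6-dihydro-2H-pyran-2-one | CCCCCCCCC[C@H](O[Si](C)(C)C(C)(C)C)C[C@@H](O[Si](C)(C)C(C)(C)C)C[C@H](O[Si](C)(C)C(C)(C)C)C[C@@H]1CC=CC(=O)O1 | intermediate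
16 | (6S)-6-[(2S,4R,6S)-2,4,6-trihydroxypentadecyl]-5,6-dihydro-2H-pyran-2-one | CCCCCCCCC[C@H](O)C[C@@H](O)C[C@H](O)C[C@@H]1CC=CC(=O)O1 | target

**Step count and risks**

Total step count: 8. Longest linear sequence: 8 steps, from 1-decanol.

Steps most likely to fail:

Step 7. The monosubstituted alkene may attack the gold-activated alkyne only slowly, so that propiolic acid is consumed by self-addition, and facial discrimination at C6 may be weak, leaving a mixture of C6 epimers. The fallback builds the ring by allylation, acylation and ring-closing metathesis. It sets out from 13. Ozonolysis (O3, CH2Cl2, −78 °C; PPh3) should give (3S,5R,7S)-3,5,7-tris(tert-butyldimethylsilyloxy)hexadecanal F1. Brown allylation with the B-allyldiisopinocampheylborane antipode that delivers the required carbinol, expected to be (−)-Ipc2B(allyl) (Et2O, −78 °C; NaOH, H2O2), should give (4S,6R,8R,10S)-6,8,10-tris(tert-butyldimethylsilyloxy)nonadec-1-en-4-ol F2 under reagent control. Acryloyl chloride and i-Pr2NEt (CH2Cl2, 0 °C) should give (4S,6R,8R,10S)-6,8,10-tris(tert-butyldimethylsilyloxy)nonadec-1-en-4-yl prop-2-enoate F3. Ring-closing metathesis with second-generation Grubbs catalyst (CH2Cl2, 40 °C) then closes C3=C4 and comes back to the route at 15.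

Step 5. On the unprotected triol, site selectivity may be lost through dehydrogenation of a secondary alcohol, the transient β-hydroxy aldehyde may undergo retro-aldol cleavage or dehydration, and catalyst-directed anti selectivity may erode. The fallback uses a protected, reagent-controlled sequence. It sets out from 8. TBSOTf and 2,6-lutidine should give (4S,6S)-4,6-bis(tert-butyldimethylsilyloxy)pentadec-1-ene F4. Ozonolysis (O3, CH2Cl2, −78 °C; PPh3) should give (3R,5S)-3,5-bis(tert-butyldimethylsilyloxy)tetradecanal F5. Brown allylation, expected to need (+)-Ipc2B(allyl), should give (4R,6S,8S)-6,8-bis(tert-butyldimethylsilyloxy)heptadec-1-en-4-ol F6. Silylation of the remaining hydroxyl with TBSOTf and 2,6-lutidine comes back to the route at 13, so steps 4 to 6 are replaced.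

Step 8. The hindered central silyl ether may cleave incompletely, and under the longer acid exposure then needed the liberated C8 hydroxyl may add to C4 of the enoate (intramolecular oxa-Michael addition). The fallback changes the protecting group to one that leaves under near-neutral conditions. It sets out from 12. TESOTf and 2,6-lutidine should give (4R,6R,8S)-4,6,8-tris(triethylsilyloxy)heptadec-1-ene F7. The gold annulation of step 7 with 14 should give (6S)-6-[(2R,4R,6S)-2,4,6-tris(triethylsilyloxy)pentadecyl]-5,6-dihydro-2H-pyran-2-one F8. Cleavage with AcOH/THF/H2O at rt comes back to the route at 16.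

**Further compounds**

F1 | step 7 | (3S,5R,7S)-3,5,7-tris(tert-butyldimethylsilyloxy)hexadecanal | CCCCCCCCC[C@H](O[Si](C)(C)C(C)(C)C)C[C@@H](O[Si](C)(C)C(C)(C)C)C[C@H](O[Si](C)(C)C(C)(C)C)CC=O
F2 | step 7 | (4S,6R,8R,10S)-6,8,10-tris(tert-butyldimethylsilyloxy)nonadec-1-en-4-ol | CCCCCCCCC[C@H](O[Si](C)(C)C(C)(C)C)C[C@@H](O[Si](C)(C)C(C)(C)C)C[C@H](O[Si](C)(C)C(C)(C)C)C[C@@H](O)CC=C
F3 | step 7 | (4S,6R,8R,10S)-6,8,10-tris(tert-butyldimethylsilyloxy)nonadec-1-en-4-yl prop-2-enoate | CCCCCCCCC[C@H](O[Si](C)(C)C(C)(C)C)C[C@@H](O[Si](C)(C)C(C)(C)C)C[C@H](O[Si](C)(C)C(C)(C)C)C[C@@H](OC(=O)C=C)CC=C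
F4 | step 5 | (4S,6S)-4,6-bis(tert-butyldimethylsilyloxy)pentadec-1-ene | CCCCCCCCC[C@H](O[Si](C)(C)C(C)(C)C)C[C@@H](O[Si](C)(C)C(C)(C)C)CC=C
F5 | step 5 | (3R,5S)-3,5-bis(tert-butyldimethylsilyloxy)tetradecanal | CCCCCCCCC[C@H](O[Si](C)(C)C(C)(C)C)C[C@@H](O[Si](C)(C)C(C)(C)C)CC=O
F6 | step 5 | (4R,6S,8S)-6,8-bis(tert-butyldimethylsilyloxy)heptadec-1-en-4-ol | CCCCCCCCC[C@H](O[Si](C)(C)C(C)(C)C)C[C@@H](O[Si](C)(C)C(C)(C)C)C[C@H](O)CC=C
F7 | step 8 | (4R,6R,8S)-4,6,8-tris(triethylsilyloxy)heptadec-1-ene | CCCCCCCCC[C@H](O[Si](CC)(CC)CC)C[C@@H](O[Si](CC)(CC)CC)C[C@H](O[Si](CC)(CC)CC)CC=C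
F8 | step 8 | (6S)-6-[(2R,4R,6S)-2,4,6-tris(triethylsilyloxy)pentadecyl]-5,6-dihydro-2H-pyran-2-one | CCCCCCCCC[C@H](O[Si](CC)(CC)CC)C[C@@H](O[Si](CC)(CC)CC)C[C@H](O[Si](CC)(CC)CC)C[C@@H]1CC=CC(=O)O1
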